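The pyranone ring is assembled on a preformed ring A through four bonds: C8a–O1 and C4a–C4 from an aryne, C3–C4 and O1–C2 from an arylacetate. The target offers the right handle: ring A carries the pyranone oxygen and C4 on adjacent carbons (C8a, C4a), and C4a is flanked by the oxygenated C5. This is the substitution a 3-alkoxybenzyne produces when it inserts into the C=O of a formamide. A single operation thus converts a 2-silylaryl triflate bearing benzyloxy and methoxy groups, DMF and a protected 2,4-dioxygenated phenylacetate into the full 3-arylcoumarin. The C6 prenyl group follows by Claisen shift from O5.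

Key step: step 8

Remark: the target has no stereocentre and its only side-chain alkene carries two identical methyl groups, so no step has to set configuration. 3-Chloro-3-methylbut-1-yne is taken as a purchased reagent.

Step 1
Reactants: 1 5-methoxyresorcinol (5-methoxybenzene-1,3-diol)
Product: 2 1-methoxy-3,5-bis(methoxymethoxy)benzene
Conditions: MOMCl, i-Pr2NEt, CH2Cl2, 0 °C → rt
Reagents that add atoms: chloromethyl methyl ether, COCCl
Why: Both phenols should be O-alkylated by the reactive α-chloro ether under amine base (Williamson-type acetal formation), giving a symmetric substrate whose two MOM groups can direct metalation to the carbon between them.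

Step 2
Reactants: 2 1-methoxy-3,5-bis(methoxymethoxy)benzene
Product: 4 2-bromo-5-methoxy-1,3-bis(methoxymethoxy)benzene, via aryllithium 3 (not isolated)
Conditions: n-BuLi, TMEDA, THF, 0 °C; then BrCCl2CCl2Br, −78 °C → rt
Reagents that add atoms: 1,2-dibromo-1,1,2,2-tetrachloroethane, BrC(Cl)(Cl)C(Cl)(Cl)Br
Why: Directed ortho-metalation should occur at C2, the only site flanked by two chelating OMOM groups (stronger directors than OMe), and the aryllithium is brominated by halogen transfer from the polyhaloethane, which collapses to tetrachloroethene.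

Step 3
Reactants: 4 2-bromo-5-methoxy-1,3-bis(methoxymethoxy)benzene
Product: 5 2-bromo-5-methoxybenzene-1,3-diol
Conditions: HCl (3 M aq.), MeOH, 50 °C
Reagents that add atoms: none
Why: Acid-catalysed methanolysis of the two aryl MOM acetals should free the resorcinol while the aryl bromide and the methyl ether are inert, which is why halogen and not silicon is carried through this acidic step.

Step 4
Reactants: 5 2-bromo-5-methoxybenzene-1,3-diol
Product: 6 3-(benzyloxy)-2-bromo-5-methoxyphenol
Conditions: BnBr (0.95 equiv), K2CO3, acetone, rt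
Reagents that add atoms: benzyl bromide, BrCc1ccccc1
Why: Williamson etherification with slightly less than one equivalent of halide should give mainly the mono-ether of the symmetric diol (the two hydroxyls are equivalent, so no regiochemical question arises), separable from recovered 5 and the bis-ether.

Step 5
Reactants: 6 3-(benzyloxy)-2-bromo-5-methoxyphenol
Product: 9 3-(benzyloxy)-5-methoxy-2-(trimethylsilyl)phenyl trifluoromethanesulfonate, via silyl ether 7 (not isolated), via lithium phenoxide 8 (not isolated)
Conditions: (Me3Si)2NH, THF, 65 °C, then evaporation; n-BuLi, THF, −78 °C; Tf2O, −78 °C → rt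
Reagents that add atoms: hexamethyldisilazane, C[Si](C)(C)N[Si](C)(C)C; trifluoromethanesulfonic anhydride, O=S(=O)(OS(=O)(=O)C(F)(F)F)C(F)(F)F
Why: O-silylation, bromine–lithium exchange, anionic 1,3 O-to-C silyl migration (retro-Brook rearrangement) and O-triflation of the resulting phenoxide form the standard one-flask conversion of an ortho-bromophenol into an ortho-silylaryl triflate, and exchange at −78 °C should outpace benzylic deprotonation.

Step 6
Reactants: 10 2,4-dihydroxyphenylacetic acid
Product: 11 methyl 2-(2,4-dihydroxyphenyl)acetate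
Conditions: MeOH, H2SO4 (cat.), reflux
Reagents that add atoms: methanol, CO
Why: Fischer esterification in excess methanol should give the methyl ester, any benzofuranone formed by lactonisation of the 2-hydroxy acid being reopened by acid-catalysed methanolysis.

Step 7
Reactants: 11 methyl 2-(2,4-dihydroxyphenyl)acetate
Product: 12 methyl 2-[2,4-bis(methoxymethoxy)phenyl]acetate
Conditions: MOMCl, i-Pr2NEt, CH2Cl2, 0 °C → rt
Reagents that add atoms: chloromethyl methyl ether, COCCl
Why: O-alkylation of both phenols with the α-chloro ether masks the acidic protons so that only the benzylic CH2 is deprotonated in the next step, and MOM ethers tolerate strong base and fluoride.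

Step 8
Reactants: 9 3-(benzyloxy)-5-methoxy-2-(trimethylsilyl)phenyl trifluoromethanesulfonate; 12 methyl 2-[2,4-bis(methoxymethoxy)phenyl]acetate; 13 N,N-dimethylformamide
Product: 19 5-(benzyloxy)-3-[2,4-bis(methoxymethoxy)phenyl]-7-methoxy-2H-chromen-2-one, via aryne 14 (not isolated), via benzoxete 15 (not isolated), via quinone methide 16 (not isolated), via sodium enolate 17 (not isolated), via amino lactone 18 (not isolated)
Conditions: 9, CsF, 13 as solvent, rt; then 17 (from 12, NaN(SiMe3)2, THF, −78 °C) added at −20 °C, then rt → 50 °C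
Reagents that add atoms: none
Why: Fluoride removes the silyl group of 9 and triflate departs to give aryne 14, whose remote carbon is attacked by the carbonyl oxygen of 13 while the aryl anion closes on the iminium carbon (formal [2+2], four-membered benzoxete 15), and electrocyclic opening gives the amino ortho-quinone methide 16. Enolate 17 then adds to the exocyclic carbon of 16 (C3–C4), the liberated phenoxide attacks the ester carbonyl in a 6-exo-trig acyl substitution (O1–C2) to give amino lactone 18, and E1cB loss of dimethylamine furnishes the aromatic pyranone of 19. The closest known reaction type is the three-component coupling of arynes, formamides and active methylene compounds or ester enolates to coumarins. No stereocentre survives, since the two sp3 centres of 18 are erased by the elimination. The step needs regioselective insertion, which the inductively withdrawing alkoxy group beside the triple bond secures by distorting the aryne so that oxygen bonds to the distal carbon (future C8a) and C4 lands on C4a next to C5–O. It also needs 13 and not the enolate to capture the aryne, which is secured by generating 14 in neat 13 before 17 is introduced.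

Step 9
Reactants: 19 5-(benzyloxy)-3-[2,4-bis(methoxymethoxy)phenyl]-7-methoxy-2H-chromen-2-one
Product: 20 3-[2,4-bis(methoxymethoxy)phenyl]-5-hydroxy-7-methoxy-2H-chromen-2-one
Conditions: H2 (1 atm), Pd/C, EtOAc, rt
Reagents that add atoms: none
Why: Hydrogenolysis of the aryl benzyl ether over palladium at atmospheric pressure should be much faster than reduction of the trisubstituted, aryl-conjugated C3–C4 bond, and MOM ethers are inert.

Step 10
Reactants: 20 3-[2,4-bis(methoxymethoxy)phenyl]-5-hydroxy-7-methoxy-2H-chromen-2-one
Product: 21 3-[2,4-bis(methoxymethoxy)phenyl]-7-methoxy-5-[(2-methylbut-3-yn-2-yl)oxy]-2H-chromen-2-one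
Conditions: 3-chloro-3-methylbut-1-yne, DBU, CuCl2·2H2O (cat.), MeCN, 0 °C → rt
Reagents that add atoms: 3-chloro-3-methylbut-1-yne, CC(C)(Cl)C#C
Why: Copper-catalysed etherification of phenols with tertiary propargylic chlorides and an amidine base is a standard way to make aryl 1,1-dimethylpropargyl ethers, and only the C5 hydroxyl is free.

Step 11
Reactants: 21 3-[2,4-bis(methoxymethoxy)phenyl]-7-methoxy-5-[(2-methylbut-3-yn-2-yl)oxy]-2H-chromen-2-one
Product: 22 3-[2,4-bis(methoxymethoxy)phenyl]-7-methoxy-5-[(2-methylbut-3-en-2-yl)oxy]-2H-chromen-2-one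
Conditions: H2 (1 atm), Pd/CaCO3 poisoned with Pb(OAc)2 (Lindlar catalyst), quinoline, EtOAc, rt
Reagents that add atoms: none
Why: Lindlar semi-hydrogenation should stop at the terminal alkene and leave the coumarin double bond and the acetals untouched.

Step 12
Reactants: 22 3-[2,4-bis(methoxymethoxy)phenyl]-7-methoxy-5-[(2-methylbut-3-en-2-yl)oxy]-2H-chromen-2-one
Product: 24 3-[2,4-bis(methoxymethoxy)phenyl]-5-hydroxy-7-methoxy-6-(3-methylbut-2-en-1-yl)-2H-chromen-2-one, via dienone 23 (not isolated)
Conditions: PhNEt2, 130 °C
Reagents that add atoms: none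
Why: Aromatic Claisen rearrangement of the tertiary allyl ether, a [3,3] shift through a chair-like transition state, can deliver the allyl terminus only to C6 because the other ortho position (C4a) is a ring-fusion carbon, and enolisation of dienone 23 restores the phenol with the prenyl group in place.

Step 13
Reactants: 24 3-[2,4-bis(methoxymethoxy)phenyl]-5-hydroxy-7-methoxy-6-(3-methylbut-2-en-1-yl)-2H-chromen-2-one
Product: 25 3-(2,4-dihydroxyphenyl)-5-hydroxy-7-methoxy-6-(3-methylbut-2-en-1-yl)-2H-chromen-2-one
Conditions: HCl (3 M aq.), MeOH, 40 °C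
Reagents that add atoms: none
Why: Mild acid-catalysed methanolysis should cleave the two aryl MOM acetals faster than the alkene is protonated, so that the prenyl group and the lactone survive if the reaction is stopped at full conversion.

Compound list
1 | 5-methoxyresorcinol | COc1cc(O)cc(O)c1 | starting material
2 | 1-methoxy-3,5-bis(methoxymethoxy)benzene | COCOc1cc(OC)cc(OCOC)c1 | intermediate
3 | 2-lithio-5-methoxy-1,3-bis(methoxymethoxy)benzene (aryllithium, not isolated) | [Li]c1c(OCOC)cc(OC)cc1OCOC | intermediate
4 | 2-bromo-5-methoxy-1,3-bis(methoxymethoxy)benzene | COCOc1cc(OC)cc(OCOC)c1Br | intermediate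
5 | 2-bromo-5-methoxybenzene-1,3-diol | COc1cc(O)c(Br)c(O)c1 | intermediate
6 | 3-(benzyloxy)-2-bromo-5-methoxyphenol | COc1cc(O)c(Br)c(OCc2ccccc2)c1 | intermediate
7 | [3-(benzyloxy)-2-bromo-5-methoxyphenoxy]trimethylsilane (silyl ether, not isolated) | COc1cc(O[Si](C)(C)C)c(Br)c(OCc2ccccc2)c1 | intermediate
8 | lithium 3-(benzyloxy)-5-methoxy-2-(trimethylsilyl)phenoxide (not isolated) | COc1cc([O-])c([Si](C)(C)C)c(OCc2ccccc2)c1.[Li+] | intermediate
9 | 3-(benzyloxy)-5-methoxy-2-(trimethylsilyl)phenyl trifluoromethanesulfonate | COc1cc(OCc2ccccc2)c([Si](C)(C)C)c(OS(=O)(=O)C(F)(F)F)c1 | intermediate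
10 | 2,4-dihydroxyphenylacetic acid | O=C(O)Cc1ccc(O)cc1O | starting material
11 | methyl 2-(2,4-dihydroxyphenyl)acetate | COC(=O)Cc1ccc(O)cc1O | intermediate
12 | methyl 2-[2,4-bis(methoxymethoxy)phenyl]acetate | COC(=O)Cc1ccc(OCOC)cc1OCOC | intermediate
13 | N,N-dimethylformamide | CN(C)C=O | starting material
14 | 3-(benzyloxy)-5-methoxybenzyne (aryne, not isolated) | COC1=CC#CC(OCc2ccccc2)=C1 | intermediate
15 | 3-(benzyloxy)-5-methoxy-N,N-dimethyl-2H-benzoxet-2-amine (racemic, not isolated) | CN(C)C1Oc2cc(OC)cc(OCc3ccccc3)c21 | intermediate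
16 | 5-(benzyloxy)-6-[(dimethylamino)methylidene]-3-methoxycyclohexa-2,4-dien-1-one, drawn as its iminium phenolate form (quinone methide, not isolated) | C[N+](C)=Cc1c([O-])cc(OC)cc1OCc1ccccc1 | intermediate
17 | sodium enolate of 12, drawn as the benzylic carbanion (not isolated) | COC(=O)[CH-]c1ccc(OCOC)cc1OCOC.[Na+] | intermediate
18 | 5-(benzyloxy)-3-[2,4-bis(methoxymethoxy)phenyl]-4-(dimethylamino)-7-methoxy-3,4-dihydro-2H-chromen-2-one (amino lactone, diastereomer mixture, both centres removed in the same step, not isolated) | COc1cc(OCc2ccccc2)c2C(N(C)C)C(c3ccc(OCOC)cc3OCOC)C(=O)Oc2c1 | intermediate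
19 | 5-(benzyloxy)-3-[2,4-bis(methoxymethoxy)phenyl]-7-methoxy-2H-chromen-2-one | COc1cc(OCc2ccccc2)c2cc(-c3ccc(OCOC)cc3OCOC)c(=O)oc2c1 | intermediate
20 | 3-[2,4-bis(methoxymethoxy)phenyl]-5-hydroxy-7-methoxy-2H-chromen-2-one | COc1cc(O)c2cc(-c3ccc(OCOC)cc3OCOC)c(=O)oc2c1 | intermediate
21 | 3-[2,4-bis(methoxymethoxy)phenyl]-7-methoxy-5-[(2-methylbut-3-yn-2-yl)oxy]-2H-chromen-2-one | COc1cc(OC(C)(C)C#C)c2cc(-c3ccc(OCOC)cc3OCOC)c(=O)oc2c1 | intermediate
22 | 3-[2,4-bis(methoxymethoxy)phenyl]-7-methoxy-5-[(2-methylbut-3-en-2-yl)oxy]-2H-chromen-2-one | COc1cc(OC(C)(C)C=C)c2cc(-c3ccc(OCOC)cc3OCOC)c(=O)oc2c1 | intermediate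
23 | 3-[2,4-bis(methoxymethoxy)phenyl]-7-methoxy-6-(3-methylbut-2-en-1-yl)-2H-chromene-2,5(6H)-dione (dienone, racemic at C6, centre lost on enolisation, not isolated) | COC1=CC2=C(C=C(c3ccc(OCOC)cc3OCOC)C(=O)O2)C(=O)C1CC=C(C)C | intermediate
24 | 3-[2,4-bis(methoxymethoxy)phenyl]-5-hydroxy-7-methoxy-6-(3-methylbut-2-en-1-yl)-2H-chromen-2-one | COc1cc2oc(=O)c(-c3ccc(OCOC)cc3OCOC)cc2c(O)c1CC=C(C)C | intermediate
25 | 3-(2,4-dihydroxyphenyl)-5-hydroxy-7-methoxy-6-(3-methylbut-2-en-1-yl)-2H-chromen-2-one (CNP0305155.0) | COc1cc2oc(=O)c(-c3ccc(O)cc3O)cc2c(O)c1CC=C(C)C | target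

Total step count: 13. Longest linear sequence: 11 steps (steps 1–5, 8, 9–13); the ring B branch (steps 6 and 7) joins at step 8.

Steps most likely to fail

Step 8. The aryne may be captured by the enolate carbon instead of the formamide oxygen if it is still being released when the enolate arrives. The quinone methide may also be consumed by a second aryne or by self-condensation before conjugate addition, and lactonisation or amine elimination may stall. The fallback separates the insertion from the ring closure and sets out from 9 and 12. Triflate 9 is treated with CsF in 13 at rt and the mixture is worked up with water, which should hydrolyse the insertion adduct to 2-(benzyloxy)-6-hydroxy-4-methoxybenzaldehyde F1. Ester 12 is saponified (LiOH, THF/H2O) to 2-[2,4-bis(methoxymethoxy)phenyl]acetic acid F2. Perkin–Oglialoro condensation of F1 with F2 (Ac2O, Et3N, 110 °C) should then close the lactone and return to the route at 19.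

Step 13. Acid may promote addition of the C5 hydroxyl across the neighbouring prenyl double bond (closure to a dimethylchroman) in competition with acetal cleavage. The fallback removes the acetals before the alkene exists and sets out from 21. Its tertiary propargylic aryl ether ionises far more slowly than a MOM acetal, so HCl in MeOH at rt should give 3-(2,4-dihydroxyphenyl)-7-methoxy-5-[(2-methylbut-3-yn-2-yl)oxy]-2H-chromen-2-one F3. Semi-hydrogenation over Pd/CaCO3 poisoned with Pb(OAc)2 gives 3-(2,4-dihydroxyphenyl)-7-methoxy-5-[(2-methylbut-3-en-2-yl)oxy]-2H-chromen-2-one F4. Heating F4 in PhNEt2 at 130 °C brings about the Claisen shift and comes back to the route at 25, with no acid used after the prenyl group is formed.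

Step 12. The tertiary allyl ether may fragment on heating (loss of the C5 unit as isoprene, regenerating the phenol) faster than it rearranges. The fallback builds the side chain from a primary allyl ether, which cannot fragment in this way, and sets out from 20. Allyl bromide and K2CO3 in acetone give 5-(allyloxy)-3-[2,4-bis(methoxymethoxy)phenyl]-7-methoxy-2H-chromen-2-one F5. Claisen rearrangement in PhNEt2 at 190 °C, again possible only towards C6, gives 6-allyl-3-[2,4-bis(methoxymethoxy)phenyl]-5-hydroxy-7-methoxy-2H-chromen-2-one F6. Cross-metathesis of F6 with 2-methylbut-2-ene and the second-generation Grubbs catalyst RuCl2(=CHPh)(PCy3)(H2IMes) in CH2Cl2 at 40 °C comes back to the route at 24.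

Further compounds
F1 | step 8 | 2-(benzyloxy)-6-hydroxy-4-methoxybenzaldehyde | COc1cc(O)c(C=O)c(OCc2ccccc2)c1
F2 | step 8 | 2-[2,4-bis(methoxymethoxy)phenyl]acetic acid | COCOc1ccc(CC(=O)O)c(OCOC)c1
F3 | step 13 | 3-(2,4-dihydroxyphenyl)-7-methoxy-5-[(2-methylbut-3-yn-2-yl)oxy]-2H-chromen-2-one | COc1cc(OC(C)(C)C#C)c2cc(-c3ccc(O)cc3O)c(=O)oc2c1
F4 | step 13 | 3-(2,4-dihydroxyphenyl)-7-methoxy-5-[(2-methylbut-3-en-2-yl)oxy]-2H-chromen-2-one | COc1cc(OC(C)(C)C=C)c2cc(-c3ccc(O)cc3O)c(=O)oc2c1
F5 | step 12 | 5-(allyloxy)-3-[2,4-bis(methoxymethoxy)phenyl]-7-methoxy-2H-chromen-2-one | COc1cc(OCC=C)c2cc(-c3ccc(OCOC)cc3OCOC)c(=O)oc2c1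
F6 | step 12 | 6-allyl-3-[2,4-bis(methoxymethoxy)phenyl]-5-hydroxy-7-methoxy-2H-chromen-2-one | COc1cc2oc(=O)c(-c3ccc(OCOC)cc3OCOC)cc2c(O)c1CC=C
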